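## Retrosynthetic overview

1. The target comes from the C6,C11-diol by double angeloylation. The C11 centre (Me, O) is built on the ring-fused lactone by enolate hydroxylation, then enolate methylation.
2. Key disconnection C7–C8: a samarium ketyl radical from a C8 aldehyde adds 10-exo to C7 of a tethered acrylate and the alkoxide then lactonises. The ten-membered carbocycle forms first and the γ-lactone second, in one operation, with C6 controlling C7 and C8.
3. The linear aldehyde–acrylate comes from a (2E,6Z)-dienal and methyl (E)-3-iodoacrylate by an asymmetric Ni/Cr alkenylation that sets C6.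
4. The dienal comes from a B-alkyl Suzuki coupling (C3–C4) of (Z)-3-methylhexa-3,5-dien-1-ol (from anhydromevalonolactone, whose ring fixes the Z alkene) with the (E)-enol triflate of methyl acetoacetate.

Assumptions: atom labels C1–C13 follow germacrane numbering (C12 lactone carbonyl, C11 its α-carbon, C7/C8 ring fusion, C6 the allylic carbinol); the target is read as 6S,7S,8R,11R, 1(10)Z,4E, with both esters (Z)-2-methylbut-2-enoates (angelates). In step 6 the ligand enantiomer is the one that delivers the 4R alcohol; the sense of induction is not predicted here.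

## Route

Step 1
Reactants: 1 4-methyl-5,6-dihydro-2H-pyran-2-one
Product: 3 (3Z)-3-methylhexa-3,5-dien-1-ol, via lactol 2 (not isolated)
Conditions: i-Bu2AlH (1.05 equiv), CH2Cl2, −78 °C; then Ph3P=CH2 (from Ph3PCH3Br, KOt-Bu; 2.5 equiv), THF, −78 °C → rt
Reagents that add atoms: methylenetriphenylphosphorane C=P(c1ccccc1)(c1ccccc1)c1ccccc1
Why: 1,2-reduction of the unsaturated lactone stops at the aluminium lactolate, which opens to the (Z)-hydroxy enal and is trapped by Wittig methylenation; the Z geometry (C9 cis to C2) is inherited from the ring and no stereocentre is formed.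

Step 2
Reactants: 4 methyl acetoacetate
Product: 5 methyl (2E)-3-{[(trifluoromethyl)sulfonyl]oxy}but-2-enoate
Conditions: Tf2O (1.2 equiv), 25% aq Me4NOH, hexanes, 5 °C → rt
Reagents that add atoms: trifluoromethanesulfonic anhydride O=S(=O)(OS(=O)(=O)C(F)(F)F)C(F)(F)F
Why: O-triflation of the acetoacetate enolate; with the non-chelating Me4N+ counter-ion the open enolate is trapped so that OTf lies trans to CO2Me (E).

Step 3
Reactants: 3 (3Z)-3-methylhexa-3,5-dien-1-ol; 5 methyl (2E)-3-{[(trifluoromethyl)sulfonyl]oxy}but-2-enoate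
Product: 7 methyl (2E,6Z)-9-hydroxy-3,7-dimethylnona-2,6-dienoate, via alkylborane 6 (not isolated)
Conditions: 9-BBN (2.2 equiv), THF, 0 °C → rt; then 5, Pd(dppf)Cl2 (5 mol %), Ph3As (10 mol %), 3 M aq K3PO4, DMF, rt
Reagents that add atoms: none
Why: 9-BBN (one equivalent is taken up by the hydroxyl) hydroborates only the terminal vinyl group of the diene, and the B-alkyl Suzuki–Miyaura coupling with the enol triflate goes with retention, forming C3–C4 and the 4E alkene.

Step 4
Reactants: 7 methyl (2E,6Z)-9-hydroxy-3,7-dimethylnona-2,6-dienoate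
Product: 8 (2E,6Z)-3,7-dimethylnona-2,6-diene-1,9-diol
Conditions: i-Bu2AlH (3.5 equiv), CH2Cl2, −78 → 0 °C
Reagents that add atoms: none
Why: 1,2-reduction of the enoate to the allylic alcohol by the aluminium hydride leaves both alkene geometries untouched.

Step 5
Reactants: 8 (2E,6Z)-3,7-dimethylnona-2,6-diene-1,9-diol
Product: 9 (2E,6Z)-9-hydroxy-3,7-dimethylnona-2,6-dienal
Conditions: MnO2 (20 equiv), CH2Cl2, rt
Reagents that add atoms: none
Why: MnO2 oxidises only the allylic alcohol, so the homoallylic primary hydroxyl (C8) is carried on unprotected.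

Step 6
Reactants: 9 (2E,6Z)-9-hydroxy-3,7-dimethylnona-2,6-dienal; 10 methyl (2E)-3-iodoprop-2-enoate
Product: 11 methyl (2E,4R,5E,9Z)-4,12-dihydroxy-6,10-dimethyldodeca-2,5,9-trienoate
Conditions: CrCl2 (4 equiv), chiral 4-isopropyloxazoline–aryl methanesulfonamide ligand (4.4 equiv), Et3N (4.4 equiv), NiCl2 (5 mol %), THF, rt
Reagents that add atoms: none
Why: asymmetric Nozaki–Hiyama–Kishi coupling, in which the alkenylchromium formed from 10 under nickel catalysis adds 1,2 to the enal within the chiral sulfonamide–chromium complex, setting C6 (4R in the chain, er of about 9:1 or better expected) with retention of the E acrylate geometry.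

Step 7
Reactants: 11 methyl (2E,4R,5E,9Z)-4,12-dihydroxy-6,10-dimethyldodeca-2,5,9-trienoate
Product: 12 methyl (2E,4R,5E,9Z)-6,10-dimethyl-4,12-bis[(triethylsilyl)oxy]dodeca-2,5,9-trienoate
Conditions: Et3SiCl (2.5 equiv), imidazole (4 equiv), CH2Cl2, 0 °C → rt
Reagents that add atoms: chlorotriethylsilane CC[Si](Cl)(CC)CC
Why: standard silylation of both hydroxyls; the C6 silyl ether later blocks lactonisation to C6 and acts as the large group for stereocontrol.

Step 8
Reactants: 12 methyl (2E,4R,5E,9Z)-6,10-dimethyl-4,12-bis[(triethylsilyl)oxy]dodeca-2,5,9-trienoate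
Product: 13 methyl (2E,4R,5E,9Z)-6,10-dimethyl-12-oxo-4-[(triethylsilyl)oxy]dodeca-2,5,9-trienoate
Conditions: (COCl)2 (4 equiv), DMSO (8 equiv), CH2Cl2, −78 → −40 °C; i-Pr2NEt, −78 °C; cold pH 7 buffer; used at once
Reagents that add atoms: none
Why: under Swern conditions the chlorosulfonium salt cleaves the primary triethylsilyl ether selectively and oxidises it in the same flask, while the secondary silyl ether survives and the cold neutral work-up avoids conjugation of the β,γ-unsaturated aldehyde.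

Step 9
Reactants: 13 methyl (2E,4R,5E,9Z)-6,10-dimethyl-12-oxo-4-[(triethylsilyl)oxy]dodeca-2,5,9-trienoate
Product: 15 (3aS,4S,5E,9Z,11aR)-6,10-dimethyl-4-[(triethylsilyl)oxy]-3a,4,7,8,11,11a-hexahydrocyclodeca[b]furan-2(3H)-one, via hydroxy ester 14 (not isolated)
Conditions: SmI2 (3 equiv, 0.02 M), t-BuOH (2 equiv), THF, 13 added over 8 h (final 0.002 M), −20 °C → rt
Reagents that add atoms: none
Why: Proposed new method: SmI2 reduces the aldehyde to a samarium ketyl radical that adds 10-exo to C7 of the tethered (E)-acrylate, the α-ester radical is reduced to the samarium enolate and protonated by t-BuOH, and the samarium alkoxide at C8 closes the γ-lactone; attack anti to the C6–OSiEt3 bond in the Felkin-type, A(1,3)-minimised conformer sets 7S, and the ketyl turning C9 away from C11 with its O–Sm toward the ester carbonyl sets 8R (trans-lactone); the closest known reactions are the intermolecular SmI2 aldehyde–acrylate γ-lactone annulation, SmI2 eight-membered ketyl–olefin cyclisations and radical macrocyclisations onto acrylates, and slow addition at high dilution suppresses pinacol coupling.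

Step 10
Reactants: 15 (3aS,4S,5E,9Z,11aR)-6,10-dimethyl-4-[(triethylsilyl)oxy]-3a,4,7,8,11,11a-hexahydrocyclodeca[b]furan-2(3H)-one
Product: 17 (3RS,3aS,4S,5E,9Z,11aR)-6,10-dimethyl-3,4-bis[(triethylsilyl)oxy]-3a,4,7,8,11,11a-hexahydrocyclodeca[b]furan-2(3H)-one, via hydroxy lactone 16 (not isolated)
Conditions: KN(SiMe3)2 (1.3 equiv), THF, −78 °C; (camphorsulfonyl)oxaziridine (1.5 equiv), −78 °C; then Et3SiOTf (2 equiv), −78 → 0 °C
Reagents that add atoms: (camphorsulfonyl)oxaziridine CC1(C)C2CCC13CS(=O)(=O)N4OC34C2; triethylsilyl trifluoromethanesulfonate CC[Si](CC)(CC)OS(=O)(=O)C(F)(F)F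
Why: oxaziridine hydroxylation of the potassium lactone enolate (Davis oxidation) with trapping of the potassium alkoxide as its silyl ether; the C11 configuration is immaterial here because the centre is re-enolised in step 11.

Step 11
Reactants: 17 (3RS,3aS,4S,5E,9Z,11aR)-6,10-dimethyl-3,4-bis[(triethylsilyl)oxy]-3a,4,7,8,11,11a-hexahydrocyclodeca[b]furan-2(3H)-one
Product: 18 (3R,3aS,4S,5E,9Z,11aR)-3,6,10-trimethyl-3,4-bis[(triethylsilyl)oxy]-3a,4,7,8,11,11a-hexahydrocyclodeca[b]furan-2(3H)-one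
Conditions: LiN(i-Pr)2 (1.5 equiv), THF/DMPU, −78 °C; MeI (5 equiv), −78 → −40 °C; C11 epimers separated on silica
Reagents that add atoms: iodomethane CI
Why: alkylation of the α-silyloxy lactone enolate, where MeI enters on the face anti to the adjacent C6 carbon (which carries the bulky silyloxy group), i.e. syn to H7, leaving the oxygen cis to C6 as required for 11R.

Step 12
Reactants: 18 (3R,3aS,4S,5E,9Z,11aR)-3,6,10-trimethyl-3,4-bis[(triethylsilyl)oxy]-3a,4,7,8,11,11a-hexahydrocyclodeca[b]furan-2(3H)-one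
Product: 19 (3R,3aR,4S,5E,9Z,11aR)-3,4-dihydroxy-3,6,10-trimethyl-3a,4,7,8,11,11a-hexahydrocyclodeca[b]furan-2(3H)-one
Conditions: Bu4NF (4 equiv), AcOH (4 equiv), THF, 0 °C → rt
Reagents that add atoms: none
Why: fluoride desilylation buffered with acetic acid avoids both alkoxide-driven translactonisation to C6 and acid-induced transannular cyclisation of the 1,5-diene (the 3a descriptor changes only through CIP priorities).

Step 13
Reactants: 19 (3R,3aR,4S,5E,9Z,11aR)-3,4-dihydroxy-3,6,10-trimethyl-3a,4,7,8,11,11a-hexahydrocyclodeca[b]furan-2(3H)-one; 20 angelic acid [(2Z)-2-methylbut-2-enoic acid]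
Product: 22 (3R,3aS,4S,5E,9Z,11aR)-3,6,10-trimethyl-2-oxo-2,3,3a,4,7,8,11,11a-octahydrocyclodeca[b]furan-3,4-diyl bis[(2Z)-2-methylbut-2-enoate], via angelic anhydride 21 (not isolated)
Conditions: 20 (6 equiv), dicyclohexylcarbodiimide (3 equiv), CH2Cl2, 0 °C → rt, filtered; then 19, LiN(SiMe3)2 (2.3 equiv), THF, −78 → −20 °C
Reagents that add atoms: none
Why: acylation of the dilithium dialkoxide by the symmetrical anhydride at low temperature esterifies both the secondary and the tertiary α-hydroxy-lactone oxygen without nucleophilic amine catalysts, so the angelates do not isomerise to tiglates.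

## Compound list

1 | 4-methyl-5,6-dihydro-2H-pyran-2-one (anhydromevalonolactone) | CC1=CC(=O)OCC1 | starting material
2 | 4-methyl-5,6-dihydro-2H-pyran-2-ol (lactol, present as its aluminium alkoxide) | CC1=CC(O)OCC1 | intermediate
3 | (3Z)-3-methylhexa-3,5-dien-1-ol | OCC/C(C)=C\C=C | intermediate
4 | methyl acetoacetate (methyl 3-oxobutanoate) | CC(=O)CC(=O)OC | starting material
5 | methyl (2E)-3-{[(trifluoromethyl)sulfonyl]oxy}but-2-enoate | COC(=O)/C=C(\C)OS(=O)(=O)C(F)(F)F | intermediate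
6 | 9-[(3Z)-6-(9-borabicyclo[3.3.1]nonan-9-yloxy)-4-methylhex-3-en-1-yl]-9-borabicyclo[3.3.1]nonane | C/C(CCOB1C2CCCC1CCC2)=C/CCB1C2CCCC1CCC2 | intermediate
7 | methyl (2E,6Z)-9-hydroxy-3,7-dimethylnona-2,6-dienoate | COC(=O)/C=C(\C)CC/C=C(/C)CCO | intermediate
8 | (2E,6Z)-3,7-dimethylnona-2,6-diene-1,9-diol | OC/C=C(\C)CC/C=C(/C)CCO | intermediate
9 | (2E,6Z)-9-hydroxy-3,7-dimethylnona-2,6-dienal | O=C/C=C(\C)CC/C=C(/C)CCO | intermediate
10 | methyl (2E)-3-iodoprop-2-enoate | COC(=O)/C=C/I | starting material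
11 | methyl (2E,4R,5E,9Z)-4,12-dihydroxy-6,10-dimethyldodeca-2,5,9-trienoate | COC(=O)/C=C/[C@@H](O)/C=C(\C)CC/C=C(/C)CCO | intermediate
12 | methyl (2E,4R,5E,9Z)-6,10-dimethyl-4,12-bis[(triethylsilyl)oxy]dodeca-2,5,9-trienoate | COC(=O)/C=C/[C@@H](O[Si](CC)(CC)CC)/C=C(\C)CC/C=C(/C)CCO[Si](CC)(CC)CC | intermediate
13 | methyl (2E,4R,5E,9Z)-6,10-dimethyl-12-oxo-4-[(triethylsilyl)oxy]dodeca-2,5,9-trienoate | COC(=O)/C=C/[C@@H](O[Si](CC)(CC)CC)/C=C(\C)CC/C=C(/C)CC=O | intermediate
14 | methyl 2-[(1S,2S,3E,7Z,10R)-10-hydroxy-4,8-dimethyl-2-[(triethylsilyl)oxy]cyclodeca-3,7-dien-1-yl]acetate (as its trivalent samarium alkoxide) | CC[Si](CC)(CC)O[C@H]1/C=C(\C)CC/C=C(/C)C[C@@H](O)[C@@H]1CC(=O)OC | intermediate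
15 | (3aS,4S,5E,9Z,11aR)-6,10-dimethyl-4-[(triethylsilyl)oxy]-3a,4,7,8,11,11a-hexahydrocyclodeca[b]furan-2(3H)-one | CC[Si](CC)(CC)O[C@H]1/C=C(\C)CC/C=C(/C)C[C@H]2OC(=O)C[C@H]12 | intermediate
16 | (3RS,3aS,4S,5E,9Z,11aR)-3-hydroxy-6,10-dimethyl-4-[(triethylsilyl)oxy]-3a,4,7,8,11,11a-hexahydrocyclodeca[b]furan-2(3H)-one (as its potassium alkoxide) | CC[Si](CC)(CC)O[C@H]1/C=C(\C)CC/C=C(/C)C[C@H]2OC(=O)C(O)[C@H]12 | intermediate
17 | (3RS,3aS,4S,5E,9Z,11aR)-6,10-dimethyl-3,4-bis[(triethylsilyl)oxy]-3a,4,7,8,11,11a-hexahydrocyclodeca[b]furan-2(3H)-one | CC[Si](CC)(CC)O[C@H]1/C=C(\C)CC/C=C(/C)C[C@H]2OC(=O)C(O[Si](CC)(CC)CC)[C@H]12 | intermediate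
18 | (3R,3aS,4S,5E,9Z,11aR)-3,6,10-trimethyl-3,4-bis[(triethylsilyl)oxy]-3a,4,7,8,11,11a-hexahydrocyclodeca[b]furan-2(3H)-one | CC[Si](CC)(CC)O[C@H]1/C=C(\C)CC/C=C(/C)C[C@H]2OC(=O)[C@](C)(O[Si](CC)(CC)CC)[C@H]12 | intermediate
19 | (3R,3aR,4S,5E,9Z,11aR)-3,4-dihydroxy-3,6,10-trimethyl-3a,4,7,8,11,11a-hexahydrocyclodeca[b]furan-2(3H)-one | O[C@H]1/C=C(\C)CC/C=C(/C)C[C@H]2OC(=O)[C@](C)(O)[C@H]12 | intermediate
20 | angelic acid, (2Z)-2-methylbut-2-enoic acid | C/C=C(/C)C(=O)O | starting material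
21 | angelic anhydride, (2Z)-2-methylbut-2-enoic anhydride | C/C=C(/C)C(=O)OC(=O)/C(C)=C\C | intermediate
22 | (3R,3aS,4S,5E,9Z,11aR)-3,6,10-trimethyl-2-oxo-2,3,3a,4,7,8,11,11a-octahydrocyclodeca[b]furan-3,4-diyl bis[(2Z)-2-methylbut-2-enoate] | C/C=C(/C)C(=O)O[C@H]1/C=C(\C)CC/C=C(/C)C[C@H]2OC(=O)[C@](C)(OC(=O)/C(C)=C\C)[C@H]12 | target

## Step count and risks

Total: 13 steps. Longest linear sequence: 12 steps (1 → 22 through steps 1 and 3–13); step 2 is a one-step side branch.

**Step 9 (radical macrocyclisation).** The ten-membered ketyl–olefin closure may lose to pinacol dimerisation, simple reduction of the aldehyde, or 8-endo addition to the C4=C5 alkene; the β,γ-unsaturated aldehyde 13 is also labile. The fallback sets out from 12 and returns at 15. Selective methanolysis of the primary silyl ether of 12 (pyridinium p-toluenesulfonate, MeOH/CH2Cl2, 0 °C) gives methyl (2E,4R,5E,9Z)-12-hydroxy-6,10-dimethyl-4-[(triethylsilyl)oxy]dodeca-2,5,9-trienoate F1. Instead of a samarium ketyl, a neutral α-hydroxyalkyl radical is then generated catalytically at C8 of F1 by hydrogen-atom transfer (Ir[dF(CF3)ppy]2(dtbbpy)PF6, quinuclidine, Bu4N+ H2PO4−, MeCN, blue light, 0.002 M). It adds to C7 of the acrylate, the α-ester radical is reduced and protonated to 14, and 14 lactonises to 15. This radical cannot be over-reduced or dimerise through samarium, it is regenerated until it cyclises, and the oxidation to 13 is bypassed.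

**Step 11 (C11 quaternary centre).** The methyl group may enter syn to C6, giving the 11-epimer, if the macrocycle shields the face next to H7. The fallback sets out from 15 and returns at 19, reversing the order so that oxygen, not carbon, is the last group to enter on the preferred face. Lactone 15 is methylated first (LiN(i-Pr)2, MeI, THF, −78 °C) to (3RS,3aS,4S,5E,9Z,11aR)-3,6,10-trimethyl-4-[(triethylsilyl)oxy]-3a,4,7,8,11,11a-hexahydrocyclodeca[b]furan-2(3H)-one F2. Its potassium enolate is then hydroxylated (KN(SiMe3)2, (camphorsulfonyl)oxaziridine, THF, −78 °C) to (3R,3aS,4S,5E,9Z,11aR)-3-hydroxy-3,6,10-trimethyl-4-[(triethylsilyl)oxy]-3a,4,7,8,11,11a-hexahydrocyclodeca[b]furan-2(3H)-one F3. Bu4NF/AcOH then gives 19.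

**Step 13 (double angeloylation).** The tertiary α-hydroxy lactone may acylate sluggishly, the C6 alkoxide may translactonise, and some angelate may isomerise to tiglate. The fallback sets out from 19 and returns at 22, building the Z alkenes on the esters instead of transferring them. Both hydroxyls are esterified with 2-[bis(2,2,2-trifluoroethoxy)phosphoryl]propanoic acid (dicyclohexylcarbodiimide, 4-(dimethylamino)pyridine, CH2Cl2; acylation runs through the phosphonoketene and tolerates tertiary alcohols) to give (3R,3aS,4S,5E,9Z,11aR)-3,6,10-trimethyl-2-oxo-2,3,3a,4,7,8,11,11a-octahydrocyclodeca[b]furan-3,4-diyl bis{2-[bis(2,2,2-trifluoroethoxy)phosphoryl]propanoate} F4. A double Still–Gennari olefination with acetaldehyde (KN(SiMe3)2, 18-crown-6, THF, −78 °C) then forms both (Z)-2-methylbut-2-enoates and gives 22.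

## Further compounds

F1 | step 9 | methyl (2E,4R,5E,9Z)-12-hydroxy-6,10-dimethyl-4-[(triethylsilyl)oxy]dodeca-2,5,9-trienoate | COC(=O)/C=C/[C@@H](O[Si](CC)(CC)CC)/C=C(\C)CC/C=C(/C)CCO
F2 | step 11 | (3RS,3aS,4S,5E,9Z,11aR)-3,6,10-trimethyl-4-[(triethylsilyl)oxy]-3a,4,7,8,11,11a-hexahydrocyclodeca[b]furan-2(3H)-one | CC[Si](CC)(CC)O[C@H]1/C=C(\C)CC/C=C(/C)C[C@H]2OC(=O)C(C)[C@H]12
F3 | step 11 | (3R,3aS,4S,5E,9Z,11aR)-3-hydroxy-3,6,10-trimethyl-4-[(triethylsilyl)oxy]-3a,4,7,8,11,11a-hexahydrocyclodeca[b]furan-2(3H)-one | CC[Si](CC)(CC)O[C@H]1/C=C(\C)CC/C=C(/C)C[C@H]2OC(=O)[C@](C)(O)[C@H]12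
F4 | step 13 | (3R,3aS,4S,5E,9Z,11aR)-3,6,10-trimethyl-2-oxo-2,3,3a,4,7,8,11,11a-octahydrocyclodeca[b]furan-3,4-diyl bis{2-[bis(2,2,2-trifluoroethoxy)phosphoryl]propanoate} | CC(C(=O)O[C@H]1/C=C(\C)CC/C=C(/C)C[C@H]2OC(=O)[C@](C)(OC(=O)C(C)P(=O)(OCC(F)(F)F)OCC(F)(F)F)[C@H]12)P(=O)(OCC(F)(F)F)OCC(F)(F)F
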